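The earlier runs and the new flask were computed for an exercise, noise included.

Sunday's run stopped at 13.3 mM of over-reaction product from 19 mM of second substrate, and Saturday's, with 44 mM of starting material instead of 20 mM, stopped at 13.1 mM.

| run | time / min | over-reaction product / % | target / % |
|---|---|---|---|
| Sunday's | 2.50 | 15.8 | 10.0 |
| Sunday's | 5.00 | 31.2 | 9.0 |
| Sunday's | 8.00 | 50.4 | 6.8 |
| Sunday's | 15.0 | 66.7 | 0 |
| Sunday's | 30.0 | 66.3 | 0 |
| Tuesday's | 1.50 | 5.0 | 5.3 |
| Tuesday's | 5.00 | 23.1 | 7.6 |
| Tuesday's | 8.00 | 38.5 | 3.5 |
| Tuesday's | 12.0 | 45.3 | 0 |
| Tuesday's | 20.0 | 49.0 | 0 |
| Saturday's | 1.50 | 2.0 | 4.1 |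
| Saturday's | 5.00 | 17.6 | 1.9 |
| Saturday's | 8.00 | 25.0 | 2.2 |
| Saturday's | 12.0 | 29.1 | 0.2 |
| Saturday's | 20.0 | 29.8 | 0 |
| Wednesday's | 1.33 | 5.8 | 8.3 |
| Wednesday's | 2.50 | 17.0 | 11.1 |
| Wednesday's | 5.00 | 37.0 | 10.9 |
| Wednesday's | 10.0 | 69.9 | 7.0 |
| Wednesday's | 20.0 | 88.7 | 0.7 |

(scatter of a reading: 1 percentage point)

all flasks: free enzyme 0.30 µM

|  | starting material | second substrate | remark | time |
|---|---|---|---|---|
| Sunday's | 20 mM | 19 mM | run made earlier |  |
| Tuesday's | 28 mM | 19 mM | run made earlier |  |
| Saturday's | 44 mM | 19 mM | run made earlier |  |
| Wednesday's | 20 mM | 28 mM | run made earlier |  |
| north-east | 20 mM (in portions, 2, over 20 min) | 19.0 mM | first portion at the start, last at 20 min | 30 min |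
| east | 20 mM | 19.0 mM (fed, over 20 min) | all else is in the flask from the start; the feed brings no volume worth counting | 30 min |
| south-east | 20 mM (fed, over 20 min) | 19.0 mM | all else is in the flask from the start; the feed brings no volume worth counting | 30 min |
| north-west | 20 mM | 19.0 mM (fed, over 2.0 min) | all else is in the flask from the start; the feed brings no volume worth counting | 30 min |
| south-west | 20 mM | 19.0 mM | everything together at the start | 30 min |

- the flask with the highest amount of over-reaction product, in percent of the starting material charged ("all alike" if they lie within 1.5 percentage points) (north-east / east / south-east / north-west / south-west / all alike)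
- final over-reaction product, as a percentage of the starting material charged, in north-east
- final over-reaction product, as a percentage of the starting material charged, in east
- final over-reaction product, as a percentage of the starting material charged, in south-east
- final over-reaction product, as a percentage of the starting material charged, in north-west
- final over-reaction product, as a percentage of the starting material charged, in south-west

Those numbers seem not to go together. The plateau ignored the starting material, so the second substrate acted as the limiting reagent, yet a third of it never appeared as product. I took that loss to be a first-order decay running beside the enzyme, and I divided one rate by the other so that time dropped out.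

Sunday's use of second substrate through the enzyme ran at 1.43 mM/min over its first 8.00 min, so I put the time to the plateau at about 9.30 min. Taking the level of second substrate to fall evenly, I set its mean at half the charge, and the missing 5.70 mM gave a decay constant of 0.0645 /min. Between 5.00 min and 8.00 min of Sunday's run, the product still to come shrank at 0.347 /min. I read this as both exits together, taking the enzyme's use at low level to be pseudo-first-order too. One minus the ratio of the two constants is 81.4 %: the kept share, the part of the second substrate that reaches the enzyme while its level is low, at this charge of free enzyme. In it neither level nor time appears. It is a reading, resting on a small remainder with a scatter of 1 percentage point.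

In east the feed brought 0.950 mM/min, less than Sunday's use, so I expected a low level and 77.3 %, above south-west, which repeats Sunday's recipe.

The forecast named east, with 56 % in north-east, 83 % in east, 58 % in south-east, 71 % in north-west and 67 % in south-west, reasoning of the slow feed “so little is lost”; for east, my figure was lower.

The simulation put east highest, at 76.1 %, with 55.1 % in north-east, 50.6 % in south-east, 68.1 % in north-west and 66.5 % in south-west.

    first complex → loaded enzyme + first product (k = 780 /s)
    second substrate + loaded enzyme ⇌ second complex (K = 130 /M, k = 81000 /M/s)
    second substrate → decomposed reagent (k = 0.00120 /s)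
    starting material + free enzyme ⇌ first complex (K = 46.0 /M, k = 2.10 × 10⁶ /M/s)
    target → over-reaction product (k = 0.0130 /s)
    second complex → free enzyme + target (k = 250 /s)

Removing the passing of second substrate into decomposed reagent turned the gap between east and south-east from 26 points into −0.68 points, the largest single effect on that pair. East itself kept 80.5 % of the second substrate it used, beside my 81.4 %. For the neighbour of east with 0.180 µM of free enzyme, I scaled the odds of keeping in step with that charge, to 2.62, and got a kept share of 72.4 %; by 30.0 min, counted as first product against decomposed reagent, that flask kept 69.0 %.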